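**Strategy.** Everything rests on cutting ring C into two pieces. O1–C8a–C4a–C4 is supplied as an ortho-quinone methide of ring A, and C2–C3 by the ring B arylacetic acid. In one operation a chiral triazolylidene turns the ring B acyl imidazole into an azolium enolate while CsF releases the quinone methide from an O-silylated ring A benzylic chloride. C3–C4 and O1–C2 form, ring C closes as a 3-aryl lactone, and C3, the only stereocentre, is set. The step exploits the fact that C4 is an unsubstituted methylene, so only the enolate face matters. Both partners carry MOM ethers. Ring B is built by two bromination/coupling pairs; reduction, Mitsunobu closure and deprotection finish.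

Key step: step 12

Assumption: the (5aS,10bR) aminoindanol-derived carbene is taken to give (3S). A pilot run with chiral HPLC decides this, and if the sense is opposite the equally available (5aR,10bS) salt is used with nothing else changed.

Design notes:
- C3 is (S) in the lactone, the diol and the target, because C2 outranks C1' and C4 in all three.
- Ring B locants follow the isoflavan, with C1' carrying the side chain.
- Ring B is brominated and coupled one position at a time. A symmetric dibromide would have to react only once, against statistics and against the tendency of bulky-phosphine palladium catalysts to couple twice.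
- The acetate is carried as the ethyl ester so that base, not acid, cleaves it.
- The benzylic chloride is made under basic conditions and used the same day.

**Step 1**
Reactants: 1 2,6-dimethoxyphenol
Product: 2 1,3-dimethoxy-2-(methoxymethoxy)benzene
Conditions: MOMCl (1.5 equiv), iPr2NEt (2 equiv), CH2Cl2, 0 °C to rt
Reagents that add atoms: chloromethyl methyl ether (MOMCl), COCCl
Why: Williamson-type O-alkylation with a highly reactive α-chloro ether caps the flanked phenol as an acetal, which also removes the para-directing free phenol so that later bromination follows the two methoxy groups.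

**Step 2**
Reactants: 2 1,3-dimethoxy-2-(methoxymethoxy)benzene
Product: 3 1-bromo-2,4-dimethoxy-3-(methoxymethoxy)benzene
Conditions: NBS (1.0 equiv), MeCN, 0 °C to rt, dark
Reagents that add atoms: N-bromosuccinimide, O=C1CCC(=O)N1Br
Why: Electrophilic aromatic bromination of a 1,2,3-trioxygenated benzene, in which the crowded central acetal oxygen is twisted out of conjugation and the two coplanar methoxy groups jointly direct bromine ortho to one and para to the other, one equivalent of NBS at low temperature stopping at the monobromide.

**Step 3**
Reactants: 3 1-bromo-2,4-dimethoxy-3-(methoxymethoxy)benzene; 4 (2-ethoxy-2-oxoethyl)zinc bromide (commercial solution)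
Product: 5 ethyl 2-[2,4-dimethoxy-3-(methoxymethoxy)phenyl]acetate
Conditions: 4 (1.5 equiv, 0.5 M), Pd(dba)2 (2 mol %), Q-Phos (2 mol %), THF, rt to 55 °C
Reagents that add atoms: none
Why: Negishi-type α-arylation with a Reformatsky reagent, in which zerovalent palladium inserts into the C–Br bond, the neutral zinc enolate transmetalates and reductive elimination forms the aryl–CH2 bond without strong base, the ethyl ester being chosen so that its later cleavage needs hydroxide and not acid.

**Step 4**
Reactants: 5 ethyl 2-[2,4-dimethoxy-3-(methoxymethoxy)phenyl]acetate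
Product: 6 ethyl 2-[5-bromo-2,4-dimethoxy-3-(methoxymethoxy)phenyl]acetate
Conditions: NBS (1.02 equiv), MeCN, −10 to 0 °C, dark
Reagents that add atoms: N-bromosuccinimide, O=C1CCC(=O)N1Br
Why: Electrophilic aromatic bromination again, directed to C5' because that carbon is ortho to the still coplanar 4'-methoxy group and para to the 2'-methoxy group whereas C6' is only para to the twisted acetal oxygen, and run cold in the dark in a polar solvent so that the ionic pathway outruns radical attack at the benzylic CH2.

**Step 5**
Reactants: 6 ethyl 2-[5-bromo-2,4-dimethoxy-3-(methoxymethoxy)phenyl]acetate; 7 3-methylbut-2-enylboronic acid pinacol ester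
Product: 8 ethyl 2-[2,4-dimethoxy-3-(methoxymethoxy)-5-(2-methylbut-3-en-2-yl)phenyl]acetate
Conditions: 7 (1.5 equiv), [Pd(allyl)Cl]2 (2 mol %), bulky biaryl monophosphine selected for branched selectivity (5 mol %), K3PO4 (3 equiv, 2 M aq), THF, 40 °C
Reagents that add atoms: none
Why: γ-Selective (branched) allyl Suzuki–Miyaura coupling, in which the prenylboronate transmetalates with allylic transposition to place palladium on the tertiary carbon and a ligand that makes reductive elimination faster than σ–π–σ isomerisation fixes the aryl–C(CH3)2 bond, the single bromide leaving no second site to couple.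

**Step 6**
Reactants: 8 ethyl 2-[2,4-dimethoxy-3-(methoxymethoxy)-5-(2-methylbut-3-en-2-yl)phenyl]acetate
Product: 9 2-[2,4-dimethoxy-3-(methoxymethoxy)-5-(2-methylbut-3-en-2-yl)phenyl]acetic acid
Conditions: LiOH·H2O (3 equiv), THF/MeOH/H2O, rt; then 1 M HCl to pH 4, 0 °C
Reagents that add atoms: lithium hydroxide, [Li+].[OH-]
Why: Saponification of an unhindered ethyl ester by acyl–oxygen cleavage, to which acetal, aryl ethers and terminal alkene are inert, with only a brief cold acidification to pH 4 so that the MOM group stays.

**Step 7**
Reactants: 9 2-[2,4-dimethoxy-3-(methoxymethoxy)-5-(2-methylbut-3-en-2-yl)phenyl]acetic acid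
Product: 10 1-(1H-imidazol-1-yl)-2-[2,4-dimethoxy-3-(methoxymethoxy)-5-(2-methylbut-3-en-2-yl)phenyl]ethan-1-one
Conditions: CDI (1.1 equiv), CH2Cl2, rt, 2 h; quick cold aqueous wash
Reagents that add atoms: 1,1'-carbonyldiimidazole, O=C(n1ccnc1)n1ccnc1
Why: Carboxyl activation with carbonyldiimidazole, driven by loss of CO2 and run under neutral conditions, gives the N-acyl imidazole without acid chloride chemistry that could harm the acetal.

**Step 8**
Reactants: 11 2,4-dihydroxybenzaldehyde
Product: 12 2-hydroxy-4-(methoxymethoxy)benzaldehyde
Conditions: MOMCl (1.05 equiv), K2CO3 (1.5 equiv), acetone, 0 °C to rt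
Reagents that add atoms: chloromethyl methyl ether (MOMCl), COCCl
Why: Regioselective Williamson-type alkylation, since the 2-hydroxyl is locked in a hydrogen bond to the aldehyde oxygen and the unchelated, more acidic 4-hydroxyl is the one alkylated by one equivalent of MOMCl with a weak base.

**Step 9**
Reactants: 12 2-hydroxy-4-(methoxymethoxy)benzaldehyde
Product: 13 2-[(tert-butyldimethylsilyl)oxy]-4-(methoxymethoxy)benzaldehyde
Conditions: TBSCl (1.2 equiv), imidazole (2.5 equiv), DMF, rt
Reagents that add atoms: tert-butyldimethylsilyl chloride, CC(C)(C)[Si](C)(C)Cl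
Why: Standard imidazole-promoted O-silylation in DMF is strong enough to break the chelate and installs the fluoride-labile trigger on the oxygen that will become O1.

**Step 10**
Reactants: 13 2-[(tert-butyldimethylsilyl)oxy]-4-(methoxymethoxy)benzaldehyde
Product: 14 {2-[(tert-butyldimethylsilyl)oxy]-4-(methoxymethoxy)phenyl}methanol
Conditions: NaBH4 (0.6 equiv), THF/MeOH, −10 to 0 °C, 20 min; sat. aq NH4Cl
Reagents that add atoms: none
Why: Chemoselective borohydride reduction of the aryl aldehyde, kept short and cold and quenched with a mild proton source so that the benzylic alkoxide has no time for O-to-O silyl migration.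

**Step 11**
Reactants: 14 {2-[(tert-butyldimethylsilyl)oxy]-4-(methoxymethoxy)phenyl}methanol
Product: 16 tert-butyl[2-(chloromethyl)-5-(methoxymethoxy)phenoxy]dimethylsilane, via benzylic mesylate 15 (not isolated)
Conditions: MsCl (1.2 equiv), Et3N (1.5 equiv), LiCl (3 equiv), THF, −10 to 0 °C; cold NaHCO3 wash, no chromatography, used the same day
Reagents that add atoms: lithium chloride, [Li+].[Cl-]; methanesulfonyl chloride (mesyl group of 15), CS(=O)(=O)Cl
Why: Mesylation followed by in situ chloride displacement (nucleophilic substitution at an activated benzylic carbon) works under basic, cold conditions that spare acetal and silyl ether, and the chloride is preferred to the bromide because this doubly donor-substituted benzylic halide ionises easily.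

**Step 12**
Reactants: 10 ring B acyl imidazole; 16 ring A silyl ether benzylic chloride
Product: 19 (3S)-3-[2,4-dimethoxy-3-(methoxymethoxy)-5-(2-methylbut-3-en-2-yl)phenyl]-7-(methoxymethoxy)chroman-2-one, via azolium enolate 17 (not isolated), via ortho-quinone methide 18 (not isolated)
Conditions: (5aS,10bR)-2-mesityl-5a,10b-dihydro-4H,6H-indeno[2,1-b][1,2,4]triazolo[4,3-d][1,4]oxazin-2-ium tetrafluoroborate (15 mol %), CsF (3 equiv), 18-crown-6 (1 equiv), 4 Å MS, THF, −20 °C; 16 (1.5 equiv) added over 2 h; cold filtration through a short silica pad
Reagents that add atoms: none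
Why: The carbene freed from the triazolium salt by CsF displaces imidazole from 10 and loss of the now acidic benzylic proton gives the Z-configured azolium enolate 17, while fluoride removes the silyl group of 16 and the phenoxide expels chloride in a 1,4-elimination to give ortho-quinone methide 18. C3 of 17 adds to the exocyclic methylene C4 of 18 in a conjugate addition driven by rearomatisation of ring A, and the phenoxide O1 thus released attacks the acyl carbon C2 in a 6-exo-trig lactonisation that closes ring C and returns the carbene, so the formal [4+2] is stepwise. The closest known reaction type is exactly this carbene-catalysed enantioselective annulation of acyl imidazole derived enolates with fluoride-generated ortho-quinone methides to 3-substituted dihydrocoumarins. C3 is the only new stereocentre and its (S) configuration is set by the catalyst, whose fused indane covers one face of the enolate so that C4 bonds to the open face. The step needs cross-coupling to win over oligomerisation of 18 and over its capture by imidazole, which the donor at C7 (a tamer quinone methide), the slow addition of 16 and its modest excess should secure, and regiochemistry is not at issue because 18 offers one electrophilic carbon and one nucleophilic oxygen. It also needs H3 to stay in place, which is served by the low temperature, the weakly basic heterogeneous fluoride and the immediate reduction in the next step.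

**Step 13**
Reactants: 19 (3S)-lactone
Product: 20 (2S)-2-[2,4-dimethoxy-3-(methoxymethoxy)-5-(2-methylbut-3-en-2-yl)phenyl]-3-[2-hydroxy-4-(methoxymethoxy)phenyl]propan-1-ol
Conditions: LiBH4 (2 equiv), THF, −20 to 0 °C, run at once on fresh 19; sat. aq NH4Cl
Reagents that add atoms: none
Why: Hydride reduction of the activated aryl ester with LiBH4 is fast at low temperature because phenoxide is a good leaving group, it turns C2 into CH2OH and so removes the acidity of H3, and it breaks no bond at C3, so the (S) configuration is carried over and locked.

**Step 14**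
Reactants: 20 (2S)-phenol alcohol
Product: 21 (3S)-3-[2,4-dimethoxy-3-(methoxymethoxy)-5-(2-methylbut-3-en-2-yl)phenyl]-7-(methoxymethoxy)chroman
Conditions: PPh3 (1.5 equiv), DIAD (1.5 equiv), THF, 0 °C to rt
Reagents that add atoms: none
Why: Intramolecular Mitsunobu etherification, in which the PPh3/DIAD couple activates the primary hydroxyl at C2 and the acidic phenol O1 displaces it in a 6-exo-tet closure, C3 being a spectator so that its configuration is untouched.

**Step 15**
Reactants: 21 (3S)-bis-MOM isoflavan
Product: 22 (3S)-3-[3-hydroxy-2,4-dimethoxy-5-(2-methylbut-3-en-2-yl)phenyl]chroman-7-ol (CNP0305994.1)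
Conditions: HCl (1.25 M in MeOH), 40 °C
Reagents that add atoms: none
Why: Acid-catalysed acetal exchange with methanol removes both MOM groups at once, while the monosubstituted alkene is too weakly basic to be protonated under these conditions, has only OCH3 and H as ring neighbours so that no cyclisation is open to it, and C3 has no acidifying group left.

**Compound list**

| No. | Name | SMILES | Role |
|---|---|---|---|
| 1 | 2,6-dimethoxyphenol | COc1cccc(OC)c1O | starting material |
| 2 | 1,3-dimethoxy-2-(methoxymethoxy)benzene | COCOc1c(OC)cccc1OC | intermediate |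
| 3 | 1-bromo-2,4-dimethoxy-3-(methoxymethoxy)benzene | COCOc1c(OC)ccc(Br)c1OC | intermediate |
| 4 | (2-ethoxy-2-oxoethyl)zinc bromide | CCOC(=O)C[Zn]Br | starting material |
| 5 | ethyl 2-[2,4-dimethoxy-3-(methoxymethoxy)phenyl]acetate | CCOC(=O)Cc1ccc(OC)c(OCOC)c1OC | intermediate |
| 6 | ethyl 2-[5-bromo-2,4-dimethoxy-3-(methoxymethoxy)phenyl]acetate | CCOC(=O)Cc1cc(Br)c(OC)c(OCOC)c1OC | intermediate |
| 7 | 3-methylbut-2-enylboronic acid pinacol ester | CC(C)=CCB1OC(C)(C)C(C)(C)O1 | starting material |
| 8 | ethyl 2-[2,4-dimethoxy-3-(methoxymethoxy)-5-(2-methylbut-3-en-2-yl)phenyl]acetate | CCOC(=O)Cc1cc(C(C)(C)C=C)c(OC)c(OCOC)c1OC | intermediate |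
| 9 | 2-[2,4-dimethoxy-3-(methoxymethoxy)-5-(2-methylbut-3-en-2-yl)phenyl]acetic acid | OC(=O)Cc1cc(C(C)(C)C=C)c(OC)c(OCOC)c1OC | intermediate |
| 10 | ring B arylacetyl imidazole | O=C(Cc1cc(C(C)(C)C=C)c(OC)c(OCOC)c1OC)n1ccnc1 | intermediate |
| 11 | 2,4-dihydroxybenzaldehyde | O=Cc1ccc(O)cc1O | starting material |
| 12 | 2-hydroxy-4-(methoxymethoxy)benzaldehyde | COCOc1ccc(C=O)c(O)c1 | intermediate |
| 13 | 2-[(tert-butyldimethylsilyl)oxy]-4-(methoxymethoxy)benzaldehyde | COCOc1ccc(C=O)c(O[Si](C)(C)C(C)(C)C)c1 | intermediate |
| 14 | {2-[(tert-butyldimethylsilyl)oxy]-4-(methoxymethoxy)phenyl}methanol | COCOc1ccc(CO)c(O[Si](C)(C)C(C)(C)C)c1 | intermediate |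
| 15 | 2-[(tert-butyldimethylsilyl)oxy]-4-(methoxymethoxy)benzyl methanesulfonate (not isolated) | COCOc1ccc(COS(C)(=O)=O)c(O[Si](C)(C)C(C)(C)C)c1 | intermediate |
| 16 | tert-butyl[2-(chloromethyl)-5-(methoxymethoxy)phenoxy]dimethylsilane | COCOc1ccc(CCl)c(O[Si](C)(C)C(C)(C)C)c1 | intermediate |
| 17 | Z-azolium enolate of the ring B acyl unit on the (5aS,10bR)-N-mesityl triazolylidene, zwitterion (not isolated) | [O-]/C(=C\c1cc(C(C)(C)C=C)c(OC)c(OCOC)c1OC)c1[n+](-c2c(C)cc(C)cc2C)nc2CO[C@H]3Cc4ccccc4[C@H]3n12 | intermediate |
| 18 | 3-(methoxymethoxy)-6-methylidenecyclohexa-2,4-dien-1-one (not isolated) | C=C1C=CC(OCOC)=CC1=O | intermediate |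
| 19 | (3S)-3-aryl-7-(methoxymethoxy)chroman-2-one | C=CC(C)(C)c1cc([C@H]2C(=O)Oc3cc(OCOC)ccc3C2)c(OC)c(OCOC)c1OC | intermediate |
| 20 | (2S)-2-aryl-3-[2-hydroxy-4-(methoxymethoxy)phenyl]propan-1-ol | OC[C@@H](Cc1ccc(OCOC)cc1O)c1cc(C(C)(C)C=C)c(OC)c(OCOC)c1OC | intermediate |
| 21 | (3S)-bis-MOM isoflavan | C=CC(C)(C)c1cc([C@H]2COc3cc(OCOC)ccc3C2)c(OC)c(OCOC)c1OC | intermediate |
| 22 | (3S)-3-[3-hydroxy-2,4-dimethoxy-5-(2-methylbut-3-en-2-yl)phenyl]chroman-7-ol | C=CC(C)(C)c1cc([C@H]2COc3cc(O)ccc3C2)c(OC)c(O)c1OC | target |

**Total step count:** 15.
**Longest linear sequence:** 11 (steps 1–7 and 12–15).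

**Three steps most likely to fail**

1. **Step 12.** What may go wrong:
   - weak facial discrimination on an enolate that carries an ortho-methoxy aryl group;
   - erosion of enantiopurity by enolisation of the product under fluoride and imidazole;
   - loss of the quinone methide to oligomerisation or to N-alkylation of imidazole.

   Fallback: auxiliary-controlled alkylation in place of catalysis, setting out from 10 and 16 and returning at 20. Compound 10 is treated with the lithium salt of (S)-4-benzyloxazolidin-2-one (n-BuLi, THF, −78 to 0 °C) to give the N-arylacetyl oxazolidinone F1. NaHMDS in THF at −78 °C forms the chelated Z-enolate, which 16 (Bu4NI cat.) alkylates on the face away from the benzyl group (Evans alkylation) to give the benzylated (2S)-imide F2. LiBH4 with one equivalent of water in THF at 0 °C removes the auxiliary reductively to give the silyl ether alcohol F3. Bu4NF buffered with AcOH (THF, 0 °C) frees the phenol and gives 20.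

2. **Step 5.** What may go wrong:
   - poor branched-to-linear selectivity;
   - slow reductive elimination beside the ortho-methoxy group;
   - protodeboronation of the allylboronate.

   Fallback: the quaternary carbon is built by enolate arylation and the vinyl group by olefination, setting out from 6 and returning at 8. Palladium-catalysed α-arylation of isobutyraldehyde with 6 ([Pd(allyl)Cl]2, Q-Phos, Cs2CO3, dioxane, 80 °C) should give the α-aryl isobutyraldehyde F4. This aldehyde cannot enolise. Wittig methylenation (Ph3PCH3Br, KHMDS, THF, −78 to 0 °C, ylide added to the aldehyde) should then give 8.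

3. **Step 11.** What may go wrong:
   - ionisation, hydrolysis or Friedel–Crafts self-alkylation of the very electron-rich benzylic halide during formation or concentration;
   - loss of the silyl group.

   Fallback: a storable ester leaving group in place of the halide, setting out from 14 and returning at 18 inside step 12. Compound 14 is acetylated (Ac2O, pyridine, DMAP cat., CH2Cl2, 0 °C) to the benzylic acetate F5, which can be chromatographed and stored. Under the conditions of step 12, run at 0 °C to rt, fluoride desilylates F5 and the phenoxide expels acetate to give the same quinone methide 18.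

**Further compounds**
F1 | step 12 | (4S)-4-benzyl-3-{2-[2,4-dimethoxy-3-(methoxymethoxy)-5-(2-methylbut-3-en-2-yl)phenyl]acetyl}oxazolidin-2-one | O=C(Cc1cc(C(C)(C)C=C)c(OC)c(OCOC)c1OC)N1C(=O)OC[C@@H]1Cc1ccccc1
F2 | step 12 | (4S)-4-benzyl-3-{(2S)-2-aryl-3-[2-(tert-butyldimethylsilyloxy)-4-(methoxymethoxy)phenyl]propanoyl}oxazolidin-2-one | O=C([C@@H](Cc1ccc(OCOC)cc1O[Si](C)(C)C(C)(C)C)c1cc(C(C)(C)C=C)c(OC)c(OCOC)c1OC)N1C(=O)OC[C@@H]1Cc1ccccc1
F3 | step 12 | (2S)-2-aryl-3-[2-(tert-butyldimethylsilyloxy)-4-(methoxymethoxy)phenyl]propan-1-ol | OC[C@@H](Cc1ccc(OCOC)cc1O[Si](C)(C)C(C)(C)C)c1cc(C(C)(C)C=C)c(OC)c(OCOC)c1OC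
F4 | step 5 | ethyl 2-[2,4-dimethoxy-3-(methoxymethoxy)-5-(2-methyl-1-oxopropan-2-yl)phenyl]acetate | CCOC(=O)Cc1cc(C(C)(C)C=O)c(OC)c(OCOC)c1OC
F5 | step 11 | 2-[(tert-butyldimethylsilyl)oxy]-4-(methoxymethoxy)benzyl acetate | COCOc1ccc(COC(C)=O)c(O[Si](C)(C)C(C)(C)C)c1
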